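**Retrosynthetic overview**
- The strategy rests on C3 (C–OH) and C4 (C=O) of pyranone ring C: two adjacent oxygenated carbons, an oxidised benzoin unit, that join C4a of ring A to C2. The C3–C4 bond is cut to a dialdehyde (aryl CHO = C4, aliphatic CHO = C3).
- Flavonol ⇐ chromane-3,4-dione ⇐ 3-hydroxychroman-4-one 15 ⇐ dialdehyde 14 by carbene-catalysed benzoin closure. Ring C is the only ring formed; rings A and B are bought.
- 14 ⇐ diol 13 ⇐ aryl ether 12, whose O1–C2 bond comes from Williamson union of salicylaldehyde 11 with α-bromo arylacetate 9.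
- 9 ⇐ aryl bromide 6 + tert-butyl acetate (C2–C1′ bond by Pd enolate arylation). 6 comes from 5-bromosalicylaldehyde by MOM protection, Baeyer–Villiger/methanolysis and prenylation, which fixes 4′-OMOM and 3′-O-prenyl.
- The three MOM acetals are removed last with a bipyridyl-buffered silyl triflate, because protic acid would also cleave the prenyl aryl ether.

Key step: step 10

Remark: the target has no stereocentre and is achiral, so no asymmetric step is needed; C2 and C3 of the intermediates are carried racemic and both become sp2 in step 11 (MOM = methoxymethyl, prenyl = 3-methylbut-2-en-1-yl).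

**Route**

Step 1
Reactants: 1 5-bromosalicylaldehyde
Product: 2 5-bromo-2-(methoxymethoxy)benzaldehyde
Conditions: MOMCl, i-Pr2NEt, CH2Cl2, 0 °C → rt
Reagents that add atoms: chloromethyl methyl ether, COCCl
Why: Williamson-type O-alkylation of the phenol by the chloromethyl ether (MOM protection) should proceed cleanly and leaves the aldehyde untouched.

Step 2
Reactants: 2 5-bromo-2-(methoxymethoxy)benzaldehyde
Product: 4 5-bromo-2-(methoxymethoxy)phenol, via aryl formate 3 (not isolated)
Conditions: mCPBA, CH2Cl2, 0 °C → rt; then K2CO3 (cat.), MeOH, rt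
Reagents that add atoms: 3-chloroperoxybenzoic acid, O=C(OO)c1cccc(Cl)c1
Why: Baeyer–Villiger (Dakin-type) oxidation, in which the electron-rich aryl group migrates to give the formate that methanolysis cleaves; it is run before the peracid-sensitive prenyl alkene is introduced and places the new phenol meta to bromine.

Step 3
Reactants: 4 5-bromo-2-(methoxymethoxy)phenol; 5 prenyl bromide
Product: 6 4-bromo-1-(methoxymethoxy)-2-(prenyloxy)benzene
Conditions: K2CO3, DMF, rt
Reagents that add atoms: none
Why: Williamson ether synthesis with a reactive allylic bromide; the MOM group does not migrate, so the regiochemistry (4-OMOM, 3-O-prenyl relative to Br at C1) is secure.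

Step 4
Reactants: 6 4-bromo-1-(methoxymethoxy)-2-(prenyloxy)benzene; 7 tert-butyl acetate
Product: 8 tert-butyl 2-[4-(methoxymethoxy)-3-(prenyloxy)phenyl]acetate
Conditions: LiHMDS (2.3 equiv), 7 (2.3 equiv), Pd(dba)2 (cat.), P(t-Bu)3 (cat.), toluene, rt
Reagents that add atoms: none
Why: Pd-catalysed α-arylation of an ester enolate (Buchwald–Hartwig type), which tolerates electron-rich aryl bromides at room temperature; the bulky tert-butyl ester and excess enolate should suppress Claisen condensation and diarylation.

Step 5
Reactants: 8 tert-butyl 2-[4-(methoxymethoxy)-3-(prenyloxy)phenyl]acetate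
Product: 9 tert-butyl 2-bromo-2-[4-(methoxymethoxy)-3-(prenyloxy)phenyl]acetate (racemic)
Conditions: LiHMDS, THF, −78 °C; enolate added to NBS, THF, −78 °C; used without chromatography
Reagents that add atoms: N-bromosuccinimide, BrN1C(=O)CCC1=O
Why: Electrophilic α-bromination of the lithium ester enolate; inverse addition at −78 °C should limit proton exchange and dibromination, and the enolate should outcompete the prenyl alkene and the arene for the bromine electrophile.

Step 6
Reactants: 10 2,4,5-trihydroxybenzaldehyde
Product: 11 2-hydroxy-4,5-bis(methoxymethoxy)benzaldehyde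
Conditions: MOMCl (2.1 equiv), i-Pr2NEt, CH2Cl2, 0 °C
Reagents that add atoms: chloromethyl methyl ether, COCCl
Why: Selective Williamson-type acetal protection; the 2-OH is hydrogen-bonded to the formyl group and is the least nucleophilic, so two equivalents of MOMCl should cap the 4- and 5-hydroxyls.

Step 7
Reactants: 11 2-hydroxy-4,5-bis(methoxymethoxy)benzaldehyde; 9 tert-butyl 2-bromo-2-[4-(methoxymethoxy)-3-(prenyloxy)phenyl]acetate
Product: 12 tert-butyl 2-[2-formyl-4,5-bis(methoxymethoxy)phenoxy]-2-[4-(methoxymethoxy)-3-(prenyloxy)phenyl]acetate (racemic)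
Conditions: K2CO3, DMF, 0 °C → rt
Reagents that add atoms: none
Why: Williamson ether synthesis by SN2 attack of the phenoxide on the activated benzylic α-bromo ester, which has no β-hydrogen for elimination; the low temperature should hold back Rap–Stoermer-type aldol closure of the product.

Step 8
Reactants: 12 tert-butyl 2-[2-formyl-4,5-bis(methoxymethoxy)phenoxy]-2-[4-(methoxymethoxy)-3-(prenyloxy)phenyl]acetate
Product: 13 2-[2-(hydroxymethyl)-4,5-bis(methoxymethoxy)phenoxy]-2-[4-(methoxymethoxy)-3-(prenyloxy)phenyl]ethan-1-ol (racemic)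
Conditions: LiAlH4, THF, 0 °C; Fieser work-up
Reagents that add atoms: none
Why: Hydride reduction of the aldehyde and the ester to the diol; acetals, aryl ethers and the trisubstituted alkene are inert to LiAlH4.

Step 9
Reactants: 13 2-[2-(hydroxymethyl)-4,5-bis(methoxymethoxy)phenoxy]-2-[4-(methoxymethoxy)-3-(prenyloxy)phenyl]ethan-1-ol
Product: 14 2-{1-[4-(methoxymethoxy)-3-(prenyloxy)phenyl]-2-oxoethoxy}-4,5-bis(methoxymethoxy)benzaldehyde (racemic)
Conditions: Dess–Martin periodinane (2.5 equiv), CH2Cl2, 0 °C → rt; Na2S2O3/NaHCO3 work-up; used crude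
Reagents that add atoms: none
Why: Dess–Martin oxidation should convert both primary alcohols to aldehydes under near-neutral conditions without over-oxidation; the dialdehyde is not stored because its α-aryloxy aldehyde enolises readily.

Step 10
Reactants: 14 2-{1-[4-(methoxymethoxy)-3-(prenyloxy)phenyl]-2-oxoethoxy}-4,5-bis(methoxymethoxy)benzaldehyde
Product: 15 rac-(2R,3R)-3-hydroxy-6,7-bis(methoxymethoxy)-2-[4-(methoxymethoxy)-3-(prenyloxy)phenyl]chroman-4-one (2,3-trans)
Conditions: 2-(pentafluorophenyl)-6,7-dihydro-5H-pyrrolo[2,1-c][1,2,4]triazol-2-ium tetrafluoroborate (20 mol %), i-Pr2NEt (20 mol %), degassed CH2Cl2, rt, Ar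
Reagents that add atoms: none
Why: Proposed new method: the triazolylidene adds reversibly to both formyl groups, but only the adduct at the aryl aldehyde (C4) should be deprotonated readily to a Breslow intermediate (benzylic, unhindered), and this acyl anion equivalent adds to the more electrophilic, α-branched C3 aldehyde, after which proton transfer and release of the carbene give the ketol. The closest known reaction type is the carbene-catalysed intramolecular crossed benzoin of salicylaldehyde-derived keto aldehydes to 3-hydroxychroman-4-ones, from which this case differs in using an enolisable α-aryloxy aldehyde as the acceptor. Ring C closes 6-exo-trig (C4 nucleophile onto the exocyclic C3=O). The new C3 centre is set by the substrate, with the C2 aryl group pseudo-equatorial so that the 2,3-trans ketol (also the thermodynamic epimer) is expected, but no control is required because C2 and C3 both become sp2 in step 11 and the regioisomeric 4-hydroxy-3-ketone would converge on the same dione. The selectivity needed is chemoselectivity: Breslow formation at C4 and not at C3, where the aryloxy group β to the carbanion would be expelled, and benzoin closure faster than aldol closure of the C2 enolate onto the aryl aldehyde to a dihydrobenzofuran. The α,α-disubstitution at C3, the reversibly adding N-C6F5 carbene and a substoichiometric hindered amine as the only base should secure both.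

Step 11
Reactants: 15 rac-(2R,3R)-3-hydroxy-6,7-bis(methoxymethoxy)-2-[4-(methoxymethoxy)-3-(prenyloxy)phenyl]chroman-4-one
Product: 17 3-hydroxy-6,7-bis(methoxymethoxy)-2-[4-(methoxymethoxy)-3-(prenyloxy)phenyl]-4H-chromen-4-one, via chromane-3,4-dione 16 (not isolated)
Conditions: Dess–Martin periodinane (1.2 equiv), CH2Cl2, 0 °C → rt; Na2S2O3/NaHCO3 work-up, Et3N (cat.) if tautomerisation is slow
Reagents that add atoms: none
Why: Dess–Martin oxidation of the α-hydroxy ketone gives the 1,2-dione, whose only α-hydrogen (C2–H) is lost to give the conjugated 3-hydroxychromone tautomer; both stereocentres are erased here.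

Step 12
Reactants: 17 3-hydroxy-6,7-bis(methoxymethoxy)-2-[4-(methoxymethoxy)-3-(prenyloxy)phenyl]-4H-chromen-4-one
Product: 19 3,6,7-trihydroxy-2-[4-hydroxy-3-(prenyloxy)phenyl]-4H-chromen-4-one, via tetrakis(trimethylsilyl) ether 18 (not isolated)
Conditions: TMSOTf, 2,2′-bipyridyl, CH3CN, 0 °C → rt; then H2O
Reagents that add atoms: none
Why: Known chemoselective cleavage of aryl MOM ethers by a silyl triflate/2,2′-bipyridyl pair, which converts ArOCH2OMe into ArOSiMe3 (hydrolysed on work-up, as is the silylated 3-OH) without free Brønsted acid, so the prenyl aryl ether, which protic acid would ionise, should survive.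

**Compound list**
1 | 5-bromosalicylaldehyde | O=Cc1cc(Br)ccc1O | starting material
2 | 5-bromo-2-(methoxymethoxy)benzaldehyde | O=Cc1cc(Br)ccc1OCOC | intermediate
3 | 5-bromo-2-(methoxymethoxy)phenyl formate | O=COc1cc(Br)ccc1OCOC | intermediate (not isolated)
4 | 5-bromo-2-(methoxymethoxy)phenol | Oc1cc(Br)ccc1OCOC | intermediate
5 | prenyl bromide (1-bromo-3-methylbut-2-ene) | CC(C)=CCBr | starting material
6 | 4-bromo-1-(methoxymethoxy)-2-[(3-methylbut-2-en-1-yl)oxy]benzene | CC(C)=CCOc1cc(Br)ccc1OCOC | intermediate
7 | tert-butyl acetate | CC(=O)OC(C)(C)C | starting material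
8 | tert-butyl 2-[4-(methoxymethoxy)-3-(prenyloxy)phenyl]acetate | CC(C)=CCOc1cc(CC(=O)OC(C)(C)C)ccc1OCOC | intermediate
9 | tert-butyl 2-bromo-2-[4-(methoxymethoxy)-3-(prenyloxy)phenyl]acetate (racemic; one enantiomer drawn) | CC(C)(C)OC(=O)[C@@H](Br)c1ccc(OCOC)c(OCC=C(C)C)c1 | intermediate
10 | 2,4,5-trihydroxybenzaldehyde | O=Cc1cc(O)c(O)cc1O | starting material
11 | 2-hydroxy-4,5-bis(methoxymethoxy)benzaldehyde | O=Cc1cc(OCOC)c(OCOC)cc1O | intermediate
12 | tert-butyl 2-[2-formyl-4,5-bis(methoxymethoxy)phenoxy]-2-[4-(methoxymethoxy)-3-(prenyloxy)phenyl]acetate (racemic; one enantiomer drawn) | CC(C)(C)OC(=O)[C@H](Oc1cc(OCOC)c(OCOC)cc1C=O)c1ccc(OCOC)c(OCC=C(C)C)c1 | intermediate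
13 | 2-[2-(hydroxymethyl)-4,5-bis(methoxymethoxy)phenoxy]-2-[4-(methoxymethoxy)-3-(prenyloxy)phenyl]ethan-1-ol (racemic; one enantiomer drawn) | OC[C@H](Oc1cc(OCOC)c(OCOC)cc1CO)c1ccc(OCOC)c(OCC=C(C)C)c1 | intermediate
14 | 2-{1-[4-(methoxymethoxy)-3-(prenyloxy)phenyl]-2-oxoethoxy}-4,5-bis(methoxymethoxy)benzaldehyde (racemic; one enantiomer drawn) | O=C[C@H](Oc1cc(OCOC)c(OCOC)cc1C=O)c1ccc(OCOC)c(OCC=C(C)C)c1 | intermediate
15 | rac-(2R,3R)-3-hydroxy-6,7-bis(methoxymethoxy)-2-[4-(methoxymethoxy)-3-(prenyloxy)phenyl]chroman-4-one (2,3-trans; one enantiomer drawn) | COCOc1ccc(cc1OCC=C(C)C)[C@@H]1[C@H](C(=O)c2cc(OCOC)c(OCOC)cc2O1)O | intermediate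
16 | 6,7-bis(methoxymethoxy)-2-[4-(methoxymethoxy)-3-(prenyloxy)phenyl]chromane-3,4-dione (C2 configurationally labile, drawn without descriptor) | O=C1C(=O)c2cc(OCOC)c(OCOC)cc2OC1c1ccc(OCOC)c(OCC=C(C)C)c1 | intermediate (not isolated)
17 | 3-hydroxy-6,7-bis(methoxymethoxy)-2-[4-(methoxymethoxy)-3-(prenyloxy)phenyl]-4H-chromen-4-one | COCOc1ccc(cc1OCC=C(C)C)-c1oc2cc(OCOC)c(OCOC)cc2c(=O)c1O | intermediate
18 | 2-[3-(prenyloxy)-4-(trimethylsilyloxy)phenyl]-3,6,7-tris(trimethylsilyloxy)-4H-chromen-4-one | CC(C)=CCOc1cc(ccc1O[Si](C)(C)C)-c1oc2cc(O[Si](C)(C)C)c(O[Si](C)(C)C)cc2c(=O)c1O[Si](C)(C)C | intermediate (not isolated)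
19 | 3,6,7-trihydroxy-2-[4-hydroxy-3-[(3-methylbut-2-en-1-yl)oxy]phenyl]-4H-chromen-4-one (achiral) | CC(C)=CCOc1cc(-c2oc3cc(O)c(O)cc3c(=O)c2O)ccc1O | target

**Step count**
Total: 12 steps. Longest linear sequence: 11 steps (steps 1–5 and 7–12); step 6 is a one-step branch.

**Steps most likely to fail**

1. Step 10 (key step). The carbene may form its Breslow intermediate at the C3 aldehyde and expel the β-aryloxide (internal redox to an acyl azolium), the amine may trigger aldol closure of the C2 enolate onto the aryl aldehyde, or hydride transfer between the two formyl groups may lead to a lactone. Fallback with known chemistry: starting from 14, samarium diiodide (THF, t-BuOH, −78 °C) effects intramolecular pinacol coupling of the two aldehydes, a known closure for dialdehydes bearing α-oxygen substituents. It forms the same C3–C4 bond and should give 6,7-bis(methoxymethoxy)-2-[4-(methoxymethoxy)-3-(prenyloxy)phenyl]chromane-3,4-diol F1 as a diastereomer mixture. Swern oxidation of both carbinols ((COCl)2, DMSO, CH2Cl2, −78 °C; Et3N) then gives dione 16, which the triethylamine tautomerises in the same flask. The fallback returns to the route at 17.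

2. Step 9. After the first oxidation the hydroxy aldehyde may close to a lactol that is oxidised on to a lactone, and the α-aryloxy aldehyde may enolise and close by aldol reaction or oxidise in air during isolation. Fallback: starting from 13, the two alcohols are oxidised in separate chemoselective operations. Activated MnO2 (CH2Cl2, rt) oxidises only the benzylic alcohol and should give 2-{2-hydroxy-1-[4-(methoxymethoxy)-3-(prenyloxy)phenyl]ethoxy}-4,5-bis(methoxymethoxy)benzaldehyde F2. The remaining aliphatic primary alcohol is then oxidised with TEMPO (cat.)/PhI(OAc)2 (CH2Cl2, rt) and the solution is taken directly into step 10. The fallback returns to the route at 14.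

3. Step 5. Proton exchange between the product and unreacted enolate may give dibromide and recovered ester, the prenyl alkene or the electron-rich ring may be brominated, and the benzylic bromide may solvolyse on handling. Fallback: starting from 8, diazo transfer (4-acetamidobenzenesulfonyl azide, DBU, CH3CN) should give tert-butyl 2-diazo-2-[4-(methoxymethoxy)-3-(prenyloxy)phenyl]acetate F3. Rh2(OAc)4-catalysed O–H insertion of its carbenoid into phenol 11 (CH2Cl2, rt, slow addition of the diazo ester) forms the O1–C2 bond directly. The fallback replaces steps 5 and 7 and returns to the route at 12.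

**Further compounds**
F1 | step 10 | 6,7-bis(methoxymethoxy)-2-[4-(methoxymethoxy)-3-(prenyloxy)phenyl]chromane-3,4-diol (mixture of diastereomers, drawn without descriptors) | COCOc1ccc(cc1OCC=C(C)C)C1Oc2cc(OCOC)c(OCOC)cc2C(O)C1O
F2 | step 9 | 2-{2-hydroxy-1-[4-(methoxymethoxy)-3-(prenyloxy)phenyl]ethoxy}-4,5-bis(methoxymethoxy)benzaldehyde (racemic; one enantiomer drawn) | OC[C@H](Oc1cc(OCOC)c(OCOC)cc1C=O)c1ccc(OCOC)c(OCC=C(C)C)c1
F3 | step 5 | tert-butyl 2-diazo-2-[4-(methoxymethoxy)-3-(prenyloxy)phenyl]acetate | CC(C)=CCOc1cc(C(=[N+]=[N-])C(=O)OC(C)(C)C)ccc1OCOC
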